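## Analysis of the target

- The target 20 is a 3,5-dihydro-2H-1-benzofuran-6-one. Ring A is a cyclohexa-2,4-dienone (C3a=C4, sp3 C5, C6=O, C7=C7a), ring B is the fused dihydrofuran (O1, C2, C3, C3a, C7a), and ring C is the 3,4,5-trimethoxyphenyl group on C2 (C1'–C6').
- It has three stereocentres. C2 (S) and C3 (S) are neighbours and carry aryl and methyl trans. C5 (R) is a quaternary carbon with allyl and methoxy, separated from C3 by C3a and C4; its allyl group lies on the face of the C2 aryl group, anti to the C3 methyl.
- Ring A is at the oxidation level of an ortho-quinone that has taken up an allyl nucleophile at C5. C6=O is a vinylogous ester through C7=C7a–O1 and has oxygen-bearing carbons on both sides.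
- The sensitive parts are the 5-allyl dienone (prone to [3,3] shifts of the allyl group to C3a or O6 on heating, and to allyl migration with aromatisation in acid), the benzylic ether O1–C2, and the easily oxidised electron-rich rings.
- The difficulty is twofold. Every ring A carbon except C4 is substituted, with three different oxygen functions in a row (C5, C6, C7), and C5 must be set relative to centres too far away to steer it.
- The strategy rests on the O1–C2 bond. It is a benzylic aryl ether whose benzylic carbon C2 is para to the oxygen on C4' of ring C. With a free hydroxyl at C4', C2 becomes the electrophilic terminus of a para-quinone methide, and O1, a phenol oxygen as long as ring A is aromatic, can add to it. Ring B is therefore closed on an aromatic ring A, and ring A is dearomatised afterwards.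

## Retrosynthetic reasoning

**C5–OCH3 (20 to 19).** The last bond cut is the O–CH3 bond of the tertiary ether at C5, giving tertiary alcohol 19. 19 already holds every carbon and stereocentre of 20, and leaving the etherification to the end keeps it clear of all oxidations. The forward step must alkylate a hindered hydroxyl next to a carbonyl without letting the allyl group migrate.

**C5–allyl (19 to 18).** Cutting the C5–allyl bond gives ortho-quinone 18. The two carbonyls of 18 differ: C6=O is a vinylogous ester (O1–C7a=C7–C6=O) next to the C7 methoxy group, while C5=O is an ordinary enone carbonyl next to C4–H. An allyl-metal reagent should therefore choose C5. The reverse order (allyl onto C5 of the arene by Claisen rearrangement from O6, then oxidation in an alcohol) looks shorter but was not adopted. In the oxidised phenol the positive charge is best stabilised at C7 by its methoxy group, so the alcohol would add at C7 or at C3a, not at the allyl-bearing C5. The price of the chosen order is that C5 is formed far from C2 and C3, without substrate control.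

**C5=O (18 to 17).** 18 is cut at the C5–O bond back to phenol 17. In 17 the para position (C3a) is substituted and only one ortho position (C5) bears hydrogen. An oxidation that proceeds by coupling at a ring C–H therefore has one site and leaves the C7 methoxy group alone.

**O-substituents (17 to 16 to 15).** The C4' oxygen must be a free phenol for ring closure and a methyl ether afterwards. O6 must be masked while ring C is oxidised and methylated, and free for the oxidation to 18. A methoxymethyl ether on O6 survives base, hydride, hydrogenation and the silver oxidant, and is removed by dilute acid.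

**O1–C2 (15 to 13 via 14).** This is the central cut. It opens ring B to the 1,2-diarylpropane 13 by way of quinone methide 14. Cutting here, and not at O1–C7a or C3–C3a, leaves two ordinary benzene rings joined by a three-carbon chain with one stereocentre (C3). The forward reaction creates C2 under the control of C3 in a five-membered closure, and only one carbon of 14 is electrophilic.

**O-benzyl groups and the C2–H/C3–H bonds (13 to 12 to 11).** The two phenols of 13 are released together from benzyl ethers, which are orthogonal to the acetal on O6. The C3 centre of 12 is traced to the E-stilbene 11 by removing H2 across C2=C3. An E-α-methylstilbene is a standard substrate for iridium-catalysed asymmetric hydrogenation, so the only stereocentre of 13 comes from a catalyst and not from a chiral starting material.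

**C2=C3 and C2–C3 (11 to 10 to 4 and 9).** 11 is the dehydration product of tertiary alcohol 10. 10 is cut at the C2–C3 bond into aryl methyl ketone 4 and the benzylic Grignard reagent 9, made from chloride 8. The methyl group of the target is the acetyl methyl of 4, so no redox adjustment at C3 is needed.

**Ring A and ring C building blocks (4 to 1; 8 to 5).** Ketone 4 comes from 1 through 2 and 3 by three successive O-alkylations. They rely on the graded reactivity of the three hydroxyls (4-OH most acidic, 2-OH chelated to the acetyl group). Chloride 8 comes from 5 through 6 and 7 by benzylation, reduction and chlorination.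

## Alternatives that were turned down

**Alternative 1: cyclobutenone and alkynyl ether cascade.**
- Disconnection: C3a–C7a, C6–C7 and C5–C6, so that rings A and B both arise from the cyclobutenone A1, which carries the C2/C3 chain ending in an ethynyl ether.
- Forward key step: heating A1 opens the four-membered ring, the resulting ketene adds to the tethered alkyne, and a second ring opening followed by six-electron electrocyclisation gives dienone A2.
- For: it is the most convergent plan. It makes both rings in one operation and delivers ring A directly at the dienone level with the allyl/methoxy carbon in place, so no late oxidation or allylation is needed. On end-game length it is stronger than the chosen route.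
- Against:
  - A2 lacks the C7 methoxy group. C7–H would have to be oxidised on a sensitive dienone.
  - The first ring opening makes C4 of A1 trigonal, so its configuration is lost. C5 is then set in the final electrocyclisation, biased only by the remote C2/C3 centres, so the C5 problem is not solved.
  - The secondary ethynyl ether of A1 has a β-hydrogen (C3–H) and can fragment by a retro-ene path at the temperature of the cascade.
  - A1 needs both C2 and C3 set beforehand and a specially substituted cyclobutenone.
- Comparison: the chosen route has a longer end game, but every intermediate before the key step is an ordinary protected phenol or arene, and the C7 oxygen is present from the start.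

**Alternative 2: catechol oxidation and oxa-Michael closure.**
- Disconnection: O1–C7a. Precursor A3 is a 3-methoxycatechol with the complete side chain and a secondary benzylic alcohol at C2.
- Forward key step: oxidation of A3 to its ortho-quinone, conjugate addition of the side-chain hydroxyl at C7a, and re-oxidation to dione A4.
- For: A4 is the same compound as 18, so the end game is shared. Ring C is complete from the start, which saves the phenol methylation and the acetal steps; on protecting-group economy this alternative is stronger. C2 and C3 are both fixed before the ring closes, so the trans relationship does not depend on equilibration.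
- Against:
  - Two stereocentres, not one, must be built in the open chain.
  - The nucleophile is a secondary alcohol, not a phenol.
  - The hydroxyl can reach two ring carbons ortho to the side chain (C7a and C4, both five-membered closures). The wanted one, C7a, is the β-carbon of the C7 enol ether and is therefore deactivated.
  - In the intermediate quinone, C3–H sits on the carbon attached to the quinone ring and can be lost by tautomerisation to a quinone methide, which erases C3.
- Comparison: the chosen route offers an electrophile with a single reactive carbon, a phenol nucleophile, and a closure with no regiochemical choice. It needs three more protecting-group operations.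

**Alternative 3: Wolff ring contraction of a 3-diazoflavanone.**
- Disconnection: C3–C3a, with ring B traced to the six-membered ring of diazoketone A5.
- Forward key step: irradiation of A5 expels nitrogen, the aryl carbon migrates from the carbonyl carbon to C3, and the alcohol solvent traps the ketene as ester A6.
- For: flavanones are easy to make, ring C and the O6 allyl ether are in place early, and no oxidation-sensitive free phenols are handled. C3 of A6 is α to an ester, so the trans isomer is available by base equilibration; on trans control this is at least as strong as the chosen route.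
- Against:
  - C2 carries the absolute configuration alone, and it lies β to the ketone in the flavanone stage. Base-mediated diazo transfer can racemise it through reversible ring opening.
  - A 1,2-hydrogen shift from C2 to the carbene carbon competes with ring contraction.
  - The ester of A6 must be reduced to a methyl group (about three steps).
  - The end game (Claisen rearrangement to C5, then oxidation in an alcohol) meets the C7-versus-C5 regiochemical problem described above. With C5 already occupied, the dione solution is closed.
- Comparison: the chosen route carries the methyl group from the acetophenone, creates C2 only in the ring closure, and keeps C5 free for the dione end game.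

Key step: step 11

Assumption (remark on the chemistry): with stilbene 11 the (S)-configured phosphinooxazoline ligand is taken to select the same alkene face as with the parent E-α-methylstilbene (R product). If the configuration of 12 proves opposite, the (R)-ligand is used.

## Steps

Step 1
Reactants: 1 gallacetophenone (2,3,4-trihydroxyacetophenone)
Product: 2 1-[2,3-dihydroxy-4-(methoxymethoxy)phenyl]ethan-1-one
Conditions: MOMCl (1.05 equiv), K2CO3 (1.1 equiv), acetone, 0 °C → rt
Reagents that add atoms: chloromethyl methyl ether, COCCl
Why: Williamson-type O-alkylation with limiting base; the 4-OH is para to the acetyl group and the most acidic unchelated phenol, the 2-OH is hydrogen-bonded to the carbonyl and the 3-OH is flanked on both sides, so the mono-ether at O4 should dominate.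

Step 2
Reactants: 2 1-[2,3-dihydroxy-4-(methoxymethoxy)phenyl]ethan-1-one
Product: 3 1-[2-hydroxy-3-methoxy-4-(methoxymethoxy)phenyl]ethan-1-one
Conditions: MeI (1.1 equiv), K2CO3 (1.2 equiv), acetone, rt
Reagents that add atoms: iodomethane, CI
Why: Selective O-methylation; the 2-OH stays chelated to the acetyl oxygen and is the least nucleophilic, so mild carbonate alkylation should stop at the 3-methyl ether, as in the classical partial methylation of gallacetophenone.

Step 3
Reactants: 3 1-[2-hydroxy-3-methoxy-4-(methoxymethoxy)phenyl]ethan-1-one
Product: 4 1-[2-(benzyloxy)-3-methoxy-4-(methoxymethoxy)phenyl]ethan-1-one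
Conditions: BnBr (1.3 equiv), K2CO3, DMF, 60 °C
Reagents that add atoms: benzyl bromide, BrCc1ccccc1
Why: The chelated 2-OH is alkylated under more forcing Williamson conditions (polar solvent, heat); the methoxymethyl acetal is stable to base.

Step 4
Reactants: 5 syringaldehyde (4-hydroxy-3,5-dimethoxybenzaldehyde)
Product: 6 4-(benzyloxy)-3,5-dimethoxybenzaldehyde
Conditions: BnBr (1.2 equiv), K2CO3, DMF, 60 °C
Reagents that add atoms: benzyl bromide, BrCc1ccccc1
Why: Williamson benzylation of the acidic syringyl phenol; benzyl is chosen so that this ether and the one in 4 are removed together in step 10 while the acetal on O6 stays.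

Step 5
Reactants: 6 4-(benzyloxy)-3,5-dimethoxybenzaldehyde
Product: 7 [4-(benzyloxy)-3,5-dimethoxyphenyl]methanol
Conditions: NaBH4, MeOH–THF, 0 °C
Reagents that add atoms: none
Why: Borohydride reduction of the aldehyde to the benzylic alcohol; no other reducible group is present.

Step 6
Reactants: 7 [4-(benzyloxy)-3,5-dimethoxyphenyl]methanol
Product: 8 2-(benzyloxy)-5-(chloromethyl)-1,3-dimethoxybenzene
Conditions: SOCl2 (1.2 equiv), CH2Cl2, 0 °C
Reagents that add atoms: thionyl chloride, ClS(Cl)=O
Why: Chlorodehydroxylation of an electron-rich benzylic alcohol through its chlorosulfite; the reactive chloride is used without purification.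

Step 7
Reactants: 8 2-(benzyloxy)-5-(chloromethyl)-1,3-dimethoxybenzene; 4 1-[2-(benzyloxy)-3-methoxy-4-(methoxymethoxy)phenyl]ethan-1-one
Product: 10 rac-2-[2-(benzyloxy)-3-methoxy-4-(methoxymethoxy)phenyl]-1-[4-(benzyloxy)-3,5-dimethoxyphenyl]propan-2-ol, via Grignard reagent 9 (not isolated)
Conditions: Mg, THF, 0 °C (slow addition of 8); then 4, THF, −20 °C → rt; aq. NH4Cl
Reagents that add atoms: none
Why: Grignard addition to a ketone forms the C2–C3 bond; the benzylic organomagnesium is made cold and dilute to hold back Wurtz coupling and, being weakly basic, should add to the aryl methyl ketone and not enolise it. The carbinol centre is racemic and disappears in step 8.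

Step 8
Reactants: 10 rac-2-[2-(benzyloxy)-3-methoxy-4-(methoxymethoxy)phenyl]-1-[4-(benzyloxy)-3,5-dimethoxyphenyl]propan-2-ol
Product: 11 2-(benzyloxy)-1-{(E)-1-[4-(benzyloxy)-3,5-dimethoxyphenyl]prop-1-en-2-yl}-3-methoxy-4-(methoxymethoxy)benzene
Conditions: PPTS (10 mol%), toluene, 80 °C, 4 Å MS
Reagents that add atoms: none
Why: Acid-catalysed E1 dehydration through a tertiary benzylic cation stabilised by the ortho and para oxygens of ring A; reversible protonation lets the alkene isomers equilibrate toward the conjugated stilbene with the aryl groups trans, and PPTS is weak enough to spare the aryl acetal. E-11 is freed from Z and exo-methylene isomers by crystallisation or chromatography before step 9.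

Step 9
Reactants: 11 2-(benzyloxy)-1-{(E)-1-[4-(benzyloxy)-3,5-dimethoxyphenyl]prop-1-en-2-yl}-3-methoxy-4-(methoxymethoxy)benzene
Product: 12 2-(benzyloxy)-1-{(2R)-1-[4-(benzyloxy)-3,5-dimethoxyphenyl]propan-2-yl}-3-methoxy-4-(methoxymethoxy)benzene
Conditions: [Ir(cod)(L)][B(C6H3(CF3)2)4] (1–2 mol%; L = (S)-4-tert-butyl-2-[2-(di-o-tolylphosphanyl)phenyl]-4,5-dihydrooxazole), H2 (50 bar), CH2Cl2, rt
Reagents that add atoms: none
Why: Iridium-catalysed asymmetric hydrogenation of an unfunctionalised trisubstituted alkene, for which E-α-methylstilbenes are the standard substrates of cationic iridium phosphinooxazoline catalysts. The chiral ligand selects the alkene face and so sets the future C3; R in 12 corresponds to 3S in 20 because O1 later raises the priority of C2. Benzyl and methoxymethyl ethers are inert to this homogeneous catalyst.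

Step 10
Reactants: 12 2-(benzyloxy)-1-{(2R)-1-[4-(benzyloxy)-3,5-dimethoxyphenyl]propan-2-yl}-3-methoxy-4-(methoxymethoxy)benzene
Product: 13 6-[(2R)-1-(4-hydroxy-3,5-dimethoxyphenyl)propan-2-yl]-2-methoxy-3-(methoxymethoxy)phenol
Conditions: H2 (1 atm), Pd/C (10 wt%), EtOAc–MeOH, rt
Reagents that add atoms: none
Why: Hydrogenolysis of both benzyl ethers over Pd/C; the acetal, the methyl ethers and the C3 centre (no activating group next to it) are untouched.

Step 11
Reactants: 13 6-[(2R)-1-(4-hydroxy-3,5-dimethoxyphenyl)propan-2-yl]-2-methoxy-3-(methoxymethoxy)phenol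
Product: 15 4-[(2S,3S)-7-methoxy-6-(methoxymethoxy)-3-methyl-2,3-dihydro-1-benzofuran-2-yl]-2,6-dimethoxyphenol, via quinone methide 14 (not isolated)
Conditions: Ag2O (2.5 equiv), CH2Cl2 (0.02 M), rt, dark; filtration through Celite
Reagents that add atoms: none
Why: Ag2O removes two electrons and two protons from the 4-alkyl-2,6-dimethoxyphenol of ring C and gives para-quinone methide 14, whose exocyclic carbon C2 is electrophilic; the ring A hydroxyl then adds to C2 in a 1,6-sense, forming O1–C2 and restoring the aromaticity of ring C. The closest known reaction type is the Ag2O generation of para-quinone methides from 4-alkyl-2,6-dimethoxyphenols and their capture by phenols, the bond construction that gives 2-aryl-2,3-dihydrobenzofurans in oxidative phenol coupling. Ring B closes in a 5-exo-trig mode, O1 attacking the exocyclic C2=C1' bond through the chain O1–C7a–C3a–C3–C2. C3 is carried over unchanged from 13; the new centre C2 is controlled by it, because in the closing transition state the C3 methyl and the quinoid ring avoid each other across the forming ring, and because the addition can revert through 14 so that the more stable 2,3-trans isomer (2S,3S) collects. The step needs chemoselective oxidation of one of two free phenols; the 2,6-dimethoxy-4-alkylphenol has the lower oxidation potential and is the only one that can give a methide stabilised by two methoxy groups, whereas the ring A phenol is a guaiacol-type phenol. Regiochemistry is not in question, since 14 has one electrophilic carbon and one phenol within reach, and dilution holds back intermolecular addition. Base is kept out so that 14 does not tautomerise to a 4-hydroxystilbene, which would erase C3.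

Step 12
Reactants: 15 4-[(2S,3S)-7-methoxy-6-(methoxymethoxy)-3-methyl-2,3-dihydro-1-benzofuran-2-yl]-2,6-dimethoxyphenol
Product: 16 (2S,3S)-7-methoxy-6-(methoxymethoxy)-3-methyl-2-(3,4,5-trimethoxyphenyl)-2,3-dihydro-1-benzofuran
Conditions: MeI (2 equiv), K2CO3 (2 equiv), acetone, rt
Reagents that add atoms: iodomethane, CI
Why: Williamson methylation of the ring C phenol, a routine operation on phenolic 2-aryl-2,3-dihydrobenzofurans; at room temperature any reversible opening of the phenoxide through the methide should reclose to the trans isomer before it matters.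

Step 13
Reactants: 16 (2S,3S)-7-methoxy-6-(methoxymethoxy)-3-methyl-2-(3,4,5-trimethoxyphenyl)-2,3-dihydro-1-benzofuran
Product: 17 (2S,3S)-7-methoxy-3-methyl-2-(3,4,5-trimethoxyphenyl)-2,3-dihydro-1-benzofuran-6-ol
Conditions: HCl (0.5 M in MeOH), THF, rt → 40 °C
Reagents that add atoms: none
Why: Acid-catalysed acetal exchange frees O6; the O1–C2 benzylic ether should survive dilute acid because a 3,4,5-trimethoxyphenyl group stabilises a benzylic cation only weakly (its 4-methoxy group is twisted out of conjugation by its neighbours).

Step 14
Reactants: 17 (2S,3S)-7-methoxy-3-methyl-2-(3,4,5-trimethoxyphenyl)-2,3-dihydro-1-benzofuran-6-ol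
Product: 18 (2S,3S)-7-methoxy-3-methyl-2-(3,4,5-trimethoxyphenyl)-2,3-dihydro-1-benzofuran-5,6-dione
Conditions: (KSO3)2NO (Fremy's salt, 2.5 equiv), KH2PO4 buffer (pH 6–7), acetone–H2O, 0 °C → rt
Reagents that add atoms: potassium nitrosodisulfonate, [K+].[K+].[O]N(S(=O)(=O)[O-])S(=O)(=O)[O-]
Why: Teuber oxidation; one nitroxyl radical takes the phenolic hydrogen and a second couples at a ring C–H, and with the para position (C3a) substituted the only such site is C5, so loss of imidodisulfonate gives the 5,6-dione with the C7 methoxy group intact, as known for 4-substituted 2-methoxyphenols. Buffered conditions and immediate use guard against enolisation of 18 toward C3.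

Step 15
Reactants: 18 (2S,3S)-7-methoxy-3-methyl-2-(3,4,5-trimethoxyphenyl)-2,3-dihydro-1-benzofuran-5,6-dione
Product: 19 (2S,3S,5R)-5-allyl-5-hydroxy-7-methoxy-3-methyl-2-(3,4,5-trimethoxyphenyl)-3,5-dihydro-1-benzofuran-6(2H)-one
Conditions: allyl bromide (3 equiv), In powder (2 equiv), DMF, rt [→ (CH2=CHCH2)3In2Br3]; then 18, DMF–THF, 0 °C; aq. NH4Cl
Reagents that add atoms: allyl bromide, C=CCBr
Why: 1,2-Addition of a preformed allylindium reagent to a quinone carbonyl; C6=O is a vinylogous ester flanked by the C7 methoxy group, so the more electrophilic and less hindered C5 carbonyl should be attacked, and the reagent is neither basic nor strongly Lewis acidic, which avoids enolisation and allyl migration. C5 is created here without reliable substrate control, since C2 and C3 are remote (approach anti to the C3 methyl, which leads to 5R, is at best slightly favoured); 19 is therefore secured by chromatographic separation of the two C5 diastereomers and its configuration is checked by NOE or X-ray analysis.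

Step 16
Reactants: 19 (2S,3S,5R)-5-allyl-5-hydroxy-7-methoxy-3-methyl-2-(3,4,5-trimethoxyphenyl)-3,5-dihydro-1-benzofuran-6(2H)-one
Product: 20 (2S,3S,5R)-5-allyl-5,7-dimethoxy-3-methyl-2-(3,4,5-trimethoxyphenyl)-3,5-dihydro-1-benzofuran-6(2H)-one
Conditions: MeI (excess), Ag2O (3 equiv), CaSO4, CH2Cl2, rt, dark
Reagents that add atoms: iodomethane, CI
Why: Purdie O-methylation of a tertiary α-hydroxy ketone, whose hydroxyl is acidified by the adjacent carbonyl; the neutral silver-assisted conditions avoid a free alkoxide (anionic oxy-Cope or α-ketol shift) and strong acid (allyl migration with aromatisation). No bond to C5 is broken, so 5R is retained.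

## Compound list

1 | gallacetophenone (2,3,4-trihydroxyacetophenone) | CC(=O)c1ccc(O)c(O)c1O | starting material
2 | 1-[2,3-dihydroxy-4-(methoxymethoxy)phenyl]ethan-1-one | CC(=O)c1ccc(OCOC)c(O)c1O | intermediate
3 | 1-[2-hydroxy-3-methoxy-4-(methoxymethoxy)phenyl]ethan-1-one | CC(=O)c1ccc(OCOC)c(OC)c1O | intermediate
4 | 1-[2-(benzyloxy)-3-methoxy-4-(methoxymethoxy)phenyl]ethan-1-one | CC(=O)c1ccc(OCOC)c(OC)c1OCc1ccccc1 | intermediate
5 | syringaldehyde (4-hydroxy-3,5-dimethoxybenzaldehyde) | COc1cc(C=O)cc(OC)c1O | starting material
6 | 4-(benzyloxy)-3,5-dimethoxybenzaldehyde | COc1cc(C=O)cc(OC)c1OCc1ccccc1 | intermediate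
7 | [4-(benzyloxy)-3,5-dimethoxyphenyl]methanol | COc1cc(CO)cc(OC)c1OCc1ccccc1 | intermediate
8 | 2-(benzyloxy)-5-(chloromethyl)-1,3-dimethoxybenzene | COc1cc(CCl)cc(OC)c1OCc1ccccc1 | intermediate
9 | [4-(benzyloxy)-3,5-dimethoxybenzyl]magnesium chloride | COc1cc(C[Mg]Cl)cc(OC)c1OCc1ccccc1 | intermediate
10 | rac-2-[2-(benzyloxy)-3-methoxy-4-(methoxymethoxy)phenyl]-1-[4-(benzyloxy)-3,5-dimethoxyphenyl]propan-2-ol | COCOc1ccc(C(C)(O)Cc2cc(OC)c(OCc3ccccc3)c(OC)c2)c(OCc2ccccc2)c1OC | intermediate
11 | 2-(benzyloxy)-1-{(E)-1-[4-(benzyloxy)-3,5-dimethoxyphenyl]prop-1-en-2-yl}-3-methoxy-4-(methoxymethoxy)benzene | COCOc1ccc(/C(C)=C/c2cc(OC)c(OCc3ccccc3)c(OC)c2)c(OCc2ccccc2)c1OC | intermediate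
12 | 2-(benzyloxy)-1-{(2R)-1-[4-(benzyloxy)-3,5-dimethoxyphenyl]propan-2-yl}-3-methoxy-4-(methoxymethoxy)benzene | COCOc1ccc([C@H](C)Cc2cc(OC)c(OCc3ccccc3)c(OC)c2)c(OCc2ccccc2)c1OC | intermediate
13 | 6-[(2R)-1-(4-hydroxy-3,5-dimethoxyphenyl)propan-2-yl]-2-methoxy-3-(methoxymethoxy)phenol | COCOc1ccc([C@H](C)Cc2cc(OC)c(O)c(OC)c2)c(O)c1OC | intermediate
14 | 4-{(2R)-2-[2-hydroxy-3-methoxy-4-(methoxymethoxy)phenyl]propylidene}-2,6-dimethoxycyclohexa-2,5-dien-1-one | COCOc1ccc([C@H](C)C=C2C=C(OC)C(=O)C(OC)=C2)c(O)c1OC | intermediate
15 | 4-[(2S,3S)-7-methoxy-6-(methoxymethoxy)-3-methyl-2,3-dihydro-1-benzofuran-2-yl]-2,6-dimethoxyphenol | COCOc1ccc2c(c1OC)O[C@H](c1cc(OC)c(O)c(OC)c1)[C@H]2C | intermediate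
16 | (2S,3S)-7-methoxy-6-(methoxymethoxy)-3-methyl-2-(3,4,5-trimethoxyphenyl)-2,3-dihydro-1-benzofuran | COCOc1ccc2c(c1OC)O[C@H](c1cc(OC)c(OC)c(OC)c1)[C@H]2C | intermediate
17 | (2S,3S)-7-methoxy-3-methyl-2-(3,4,5-trimethoxyphenyl)-2,3-dihydro-1-benzofuran-6-ol | Oc1ccc2c(c1OC)O[C@H](c1cc(OC)c(OC)c(OC)c1)[C@H]2C | intermediate
18 | (2S,3S)-7-methoxy-3-methyl-2-(3,4,5-trimethoxyphenyl)-2,3-dihydro-1-benzofuran-5,6-dione | O=C1C=C2C(=C(OC)C1=O)O[C@H](c1cc(OC)c(OC)c(OC)c1)[C@H]2C | intermediate
19 | (2S,3S,5R)-5-allyl-5-hydroxy-7-methoxy-3-methyl-2-(3,4,5-trimethoxyphenyl)-3,5-dihydro-1-benzofuran-6(2H)-one | C=CC[C@@]1(O)C=C2C(=C(OC)C1=O)O[C@H](c1cc(OC)c(OC)c(OC)c1)[C@H]2C | intermediate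
20 | (2S,3S,5R)-5-allyl-5,7-dimethoxy-3-methyl-2-(3,4,5-trimethoxyphenyl)-3,5-dihydro-1-benzofuran-6(2H)-one | C=CC[C@@]1(OC)C=C2C(=C(OC)C1=O)O[C@H](c1cc(OC)c(OC)c(OC)c1)[C@H]2C | target

## Step count and least certain steps

Total step count: 16. Longest linear sequence: 13 steps (steps 1–3 and 7–16; the branch through steps 4–6 and 7–16 is equally long).

**Step 11 (key step).** The most likely failures are loss of the C3 configuration and loss of material to side reactions.
- C3 can be lost if 14 tautomerises to the conjugated 4-hydroxystilbene before or after ring closure, because C3–H is activated through the methide.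
- Material can be lost through oxidation of the ring A phenol or intermolecular addition, because both phenols are electron-rich.
- Fallback, from 11 back to 15: C2 is made electrophilic by ionisation, not by oxidation.
  - Asymmetric hydroboration–oxidation of 11 (monoisopinocampheylborane of the appropriate antipode, then NaBO3) should add H and OH syn across the E-alkene. It gives the benzylic alcohol (1S,2S)-2-[2-(benzyloxy)-3-methoxy-4-(methoxymethoxy)phenyl]-1-[4-(benzyloxy)-3,5-dimethoxyphenyl]propan-1-ol F1.
  - Hydrogenolysis of the benzyl ethers (H2, Pd/C, EtOAc, stopped once they are gone) gives 6-[(1S,2S)-1-hydroxy-1-(4-hydroxy-3,5-dimethoxyphenyl)propan-2-yl]-2-methoxy-3-(methoxymethoxy)phenol F2.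
  - F2 is a 4-hydroxybenzyl alcohol. With catalytic PPTS it loses water to the same methide 14 and closes to 15 under thermodynamic control. This path also bypasses steps 9 and 10.

**Step 9.** The most likely failure is incomplete conversion or reduced enantioselectivity.
- The ortho-benzyloxy group twists ring A out of the alkene plane and crowds the catalyst.
- Any Z isomer left from the equilibrating dehydration of step 8 is reduced to the other enantiomer.
- Fallback, from 4 back to 12, avoiding the stilbene altogether:
  - Wittig methylenation (Ph3P=CH2, THF) gives 2-(benzyloxy)-3-methoxy-4-(methoxymethoxy)-1-(prop-1-en-2-yl)benzene F3.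
  - Catalytic enantioselective hydroboration of this 1,1-disubstituted alkene with HBpin (CoCl2 complex of a chiral iminopyridine–oxazoline ligand, activated with NaBHEt3) sets the centre in the C–H bond-forming step. It gives 2-{(2R)-2-[2-(benzyloxy)-3-methoxy-4-(methoxymethoxy)phenyl]propyl}-4,4,5,5-tetramethyl-1,3,2-dioxaborolane F4.
  - Suzuki–Miyaura coupling (Pd(OAc)2, RuPhos, K3PO4, toluene–H2O, 90 °C) with 2-(benzyloxy)-5-bromo-1,3-dimethoxybenzene F5 gives 12. F5 is made from commercial 4-bromo-2,6-dimethoxyphenol with BnBr and K2CO3.

**Step 15.** The most likely failure is poor facial selectivity at C5, because the nearest stereocentre is three bonds away and lies almost in the ring plane. Attack at the C6 carbonyl or electron-transfer reduction of the quinone is a lesser risk.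
- Fallback, from 18 to 20, relaying the configuration from C3 through C3a:
  - Hosomi–Sakurai conjugate allylation (allyltrimethylsilane, TiCl4, CH2Cl2, −78 °C) at C3a, the β-carbon of the C5 enone, should occur anti to the adjacent C3 methyl. It gives (2S,3S,3aS)-3a-allyl-5-hydroxy-7-methoxy-3-methyl-2-(3,4,5-trimethoxyphenyl)-3,3a-dihydro-1-benzofuran-6(2H)-one F6.
  - Methylation of its acidic enol (Me2SO4, K2CO3, acetone) gives (2S,3S,3aS)-3a-allyl-5,7-dimethoxy-3-methyl-2-(3,4,5-trimethoxyphenyl)-3,3a-dihydro-1-benzofuran-6(2H)-one F7.
  - Heating (toluene, 110 °C) should move the allyl group suprafacially from C3a to C5 by Cope rearrangement. This is the direction 3a-allyl hydrobenzofuranones of this family take on heating, and it gives 20 with the allyl group anti to the C3 methyl (5R).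
  - The regiochemistry of the conjugate addition is the open point of this detour.

**Step 16.** The most likely failure is sluggish alkylation of the tertiary hydroxyl. Under more forcing conditions the allyl group may migrate, by oxy-Cope shift to C3a via the alkoxide or by acid-promoted 1,2-shift with aromatisation.
- Fallback, from 19 to 20, using the migration deliberately:
  - KH with 18-crown-6 in THF at 0 °C converts 19 by anionic oxy-Cope rearrangement (suprafacial, C5 to C3a) into potassium (2S,3S,3aS)-3a-allyl-7-methoxy-3-methyl-6-oxo-2-(3,4,5-trimethoxyphenyl)-2,3,3a,6-tetrahydro-1-benzofuran-5-olate F8.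
  - The enolate oxygen is methylated with Me2SO4 to the 3a-allyl methyl ether F7 described under step 15.
  - The thermal Cope rearrangement then returns the allyl group to the same face of C5 and gives 20. The methyl group is thus placed on an enolate oxygen and not on a tertiary alkoxide.

## Further compounds

F1 | step 11 | (1S,2S)-2-[2-(benzyloxy)-3-methoxy-4-(methoxymethoxy)phenyl]-1-[4-(benzyloxy)-3,5-dimethoxyphenyl]propan-1-ol | COCOc1ccc([C@H](C)[C@H](O)c2cc(OC)c(OCc3ccccc3)c(OC)c2)c(OCc2ccccc2)c1OC
F2 | step 11 | 6-[(1S,2S)-1-hydroxy-1-(4-hydroxy-3,5-dimethoxyphenyl)propan-2-yl]-2-methoxy-3-(methoxymethoxy)phenol | COCOc1ccc([C@H](C)[C@H](O)c2cc(OC)c(O)c(OC)c2)c(O)c1OC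
F3 | step 9 | 2-(benzyloxy)-3-methoxy-4-(methoxymethoxy)-1-(prop-1-en-2-yl)benzene | C=C(C)c1ccc(OCOC)c(OC)c1OCc1ccccc1
F4 | step 9 | 2-{(2R)-2-[2-(benzyloxy)-3-methoxy-4-(methoxymethoxy)phenyl]propyl}-4,4,5,5-tetramethyl-1,3,2-dioxaborolane | COCOc1ccc([C@H](C)CB2OC(C)(C)C(C)(C)O2)c(OCc2ccccc2)c1OC
F5 | step 9 | 2-(benzyloxy)-5-bromo-1,3-dimethoxybenzene | COc1cc(Br)cc(OC)c1OCc1ccccc1
F6 | step 15 | (2S,3S,3aS)-3a-allyl-5-hydroxy-7-methoxy-3-methyl-2-(3,4,5-trimethoxyphenyl)-3,3a-dihydro-1-benzofuran-6(2H)-one | C=CC[C@]12C=C(O)C(=O)C(OC)=C1O[C@H](c1cc(OC)c(OC)c(OC)c1)[C@H]2C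
F7 | step 15 | (2S,3S,3aS)-3a-allyl-5,7-dimethoxy-3-methyl-2-(3,4,5-trimethoxyphenyl)-3,3a-dihydro-1-benzofuran-6(2H)-one | C=CC[C@]12C=C(OC)C(=O)C(OC)=C1O[C@H](c1cc(OC)c(OC)c(OC)c1)[C@H]2C
F8 | step 16 | potassium (2S,3S,3aS)-3a-allyl-7-methoxy-3-methyl-6-oxo-2-(3,4,5-trimethoxyphenyl)-2,3,3a,6-tetrahydro-1-benzofuran-5-olate | C=CC[C@]12C=C([O-])C(=O)C(OC)=C1O[C@H](c1cc(OC)c(OC)c(OC)c1)[C@H]2C.[K+]
A1 | alternative 1 | 4-allyl-2-[(1S,2S)-1-(ethynyloxy)-1-(3,4,5-trimethoxyphenyl)propan-2-yl]-4-methoxycyclobut-2-en-1-one (either configuration at C4) | C#CO[C@H](c1cc(OC)c(OC)c(OC)c1)[C@@H](C)C1=CC(CC=C)(OC)C1=O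
A2 | alternative 1 | (2S,3S,5R)-5-allyl-5-methoxy-3-methyl-2-(3,4,5-trimethoxyphenyl)-3,5-dihydro-1-benzofuran-6(2H)-one | C=CC[C@@]1(OC)C=C2C(=CC1=O)O[C@H](c1cc(OC)c(OC)c(OC)c1)[C@H]2C
A3 | alternative 2 | 5-[(1S,2S)-1-hydroxy-1-(3,4,5-trimethoxyphenyl)propan-2-yl]-3-methoxybenzene-1,2-diol | O[C@H](c1cc(OC)c(OC)c(OC)c1)[C@@H](C)c1cc(O)c(O)c(OC)c1
A4 | alternative 2 | (2S,3S)-7-methoxy-3-methyl-2-(3,4,5-trimethoxyphenyl)-2,3-dihydro-1-benzofuran-5,6-dione | O=C1C=C2C(=C(OC)C1=O)O[C@H](c1cc(OC)c(OC)c(OC)c1)[C@H]2C
A5 | alternative 3 | (2R)-7-(allyloxy)-3-diazo-8-methoxy-2-(3,4,5-trimethoxyphenyl)chroman-4-one | C=CCOc1ccc2c(c1OC)O[C@H](c1cc(OC)c(OC)c(OC)c1)C(=[N+]=[N-])C2=O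
A6 | alternative 3 | methyl (2S,3S)-6-(allyloxy)-7-methoxy-2-(3,4,5-trimethoxyphenyl)-2,3-dihydro-1-benzofuran-3-carboxylate | C=CCOc1ccc2c(c1OC)O[C@H](c1cc(OC)c(OC)c(OC)c1)[C@H]2C(=O)OC
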